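**Assumption:** the SMILES is read as drawn, i.e. the trans-fused hydroazulene (1S,5R,6S,7R,9S,11S,12S,14R). Positions are given in dictyol numbering: C1/C5 ring fusion, C2–C4 cyclopentene with the C17 methyl on C4, C6 (OH), C7 (side chain), C8, C9 (OH), C10 (exocyclic C18), then C11 (C19 methyl), C12 (OAc), C13, C14 (OH), C15 (=C16, C20 methyl).

## Retrosynthetic overview

1. Target 29 ⇐ 27 by desilylation and Negishi methylation; the C3=C4 alkene is carried as an enol triflate so that it is blind to oxidants.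
2. 27 ⇐ bis-epoxide 26 by double epoxide → allylic alcohol transposition. The C14–O bond (Shi epoxidation, reagent control) and the C9–O bond (peracid, substrate control) are made on two latent trisubstituted alkenes.
3. Seven-membered ring (second ring) by ring-closing metathesis C9=C10 of diene 24; C12–C13 by α-prenylation/acetylation of aldehyde 21.
4. Five-membered ring (first ring) is bought as cyclopentenone 14; an asymmetric isopropenyl 1,4-addition/boron aldol with aldehyde 10 sets C1, C5 and C6.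
5. Aldehyde 10 ⇐ Ireland–Claisen rearrangement with chirality transfer from (S)-pent-3-en-2-ol (sets C7/C11), then selective ozonolysis.

## Route

Step 1
Reactants: 1 (E)-pent-3-en-2-ol (racemic)
Product: 2 (2S,3E)-pent-3-en-2-ol
Conditions: Novozym 435 (immobilised Candida antarctica lipase B), vinyl acetate (0.6 equiv), hexane, 30 °C, to ca. 55% conversion; recover the unreacted alcohol
Reagents that add atoms: none
Why: Lipase-catalysed kinetic resolution (Kazlauskas rule) acetylates only the (R)-alcohol and leaves (S)-2 in high ee.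

Step 2
Reactants: 2 (2S,3E)-pent-3-en-2-ol; 3 pent-4-enoyl chloride
Product: 4 (2S,3E)-pent-3-en-2-yl pent-4-enoate
Conditions: Et3N, DMAP (cat.), CH2Cl2, 0 → 23 °C
Reagents that add atoms: none
Why: DMAP-catalysed acylation of the secondary alcohol by the acid chloride leaves the carbinol stereocentre untouched.

Step 3
Reactants: 4 (2S,3E)-pent-3-en-2-yl pent-4-enoate
Product: 7 methyl (2R,3R,4E)-3-methyl-2-(prop-2-en-1-yl)hex-4-enoate, via silyl ketene acetal 5 (not isolated), via trimethylsilyl ester 6 (not isolated)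
Conditions: LiN(iPr)2, THF, −78 °C; Me3SiCl; −78 → 60 °C; then CsF, MeI, DMF, 23 °C
Reagents that add atoms: iodomethane, CI
Why: Ireland–Claisen rearrangement, in which kinetic enolisation in THF gives the (E)-silyl ketene acetal and a chair transition state with the carbinol methyl equatorial transfers the C–O chirality to C7 and C11 (anti, new E-alkene), followed by fluoride-assisted O-methylation of the silyl ester.

Step 4
Reactants: 7 methyl (2R,3R,4E)-3-methyl-2-(prop-2-en-1-yl)hex-4-enoate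
Product: 9 methyl (2R,3S)-4,4-dimethoxy-3-methyl-2-(prop-2-en-1-yl)butanoate, via aldehyde ester 8 (not isolated)
Conditions: O3 (1.0 equiv, Sudan Red 7B end point), CH2Cl2/MeOH, −78 °C; Me2S; then HC(OMe)3, TsOH (cat.), MeOH, 23 °C
Reagents that add atoms: trimethyl orthoformate, COC(OC)OC
Why: Chemoselective ozonolysis cleaves the more electron-rich 1,2-disubstituted alkene roughly ten times faster than the terminal allyl group, and acid-catalysed acetalisation masks the new C12 aldehyde.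

Step 5
Reactants: 9 methyl (2R,3S)-4,4-dimethoxy-3-methyl-2-(prop-2-en-1-yl)butanoate
Product: 10 (2R,3S)-4,4-dimethoxy-3-methyl-2-(prop-2-en-1-yl)butanal
Conditions: iBu2AlH (1.05 equiv), CH2Cl2, −78 °C; aq. KNaC4H4O6
Reagents that add atoms: none
Why: Partial reduction of the α-branched methyl ester by iBu2AlH stops at the aluminium hemiacetal at −78 °C and gives the aldehyde on work-up without touching a stereocentre.

Step 6
Reactants: 11 (prop-1-en-2-yl)magnesium bromide; 12 9-chloro-9-borabicyclo[3.3.1]nonane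
Product: 13 9-(prop-1-en-2-yl)-9-borabicyclo[3.3.1]nonane
Conditions: Et2O/hexane, −78 → 23 °C; filtration under Ar
Reagents that add atoms: none
Why: Salt metathesis (B–Cl for C–Mg) is driven by precipitation of the magnesium halide.

Step 7
Reactants: 14 cyclopent-2-en-1-one; 13 9-(prop-1-en-2-yl)-9-borabicyclo[3.3.1]nonane; 10 (2R,3S)-4,4-dimethoxy-3-methyl-2-(prop-2-en-1-yl)butanal
Product: 17 (2S,3S)-2-[(1S,2R,3S)-1-hydroxy-4,4-dimethoxy-3-methyl-2-(prop-2-en-1-yl)butyl]-3-(prop-1-en-2-yl)cyclopentan-1-one, via boron enolate 15 (not isolated), via boron aldolate 16 (not isolated)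
Conditions: [Rh(OMe)(cod)]2 (1.5 mol %), (S)-BINAP (3.3 mol %), toluene, 80 °C, 1 h; then 10, −78 → 0 °C; pH 7 buffer/MeOH
Reagents that add atoms: none
Why: Proposed new method: boron-to-rhodium transmetalation from 13 gives a rhodium–BINAP isopropenyl complex that inserts cyclopentenone enantioselectively, the oxa-π-allyl rhodium species is turned over by 13 under aprotic conditions to give the chiral boron enolate 15 instead of being protonated, and 15 adds to 10 through a closed Zimmerman–Traxler transition state (E-enolate gives the anti aldol, attack trans to the new isopropenyl group, Felkin–Anh face of 10, a fully matched case) so that C1, C5 and C6 are set in one flask; the closest known chemistry is the Hayashi–Miyaura asymmetric 1,4-addition and the generation of chiral boron enolates from B-aryl-9-BBN reagents with aldol trapping, which has not been shown for a 1-substituted alkenyl-9-BBN.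

Step 8
Reactants: 17 (2S,3S)-2-[(1S,2R,3S)-1-hydroxy-4,4-dimethoxy-3-methyl-2-(prop-2-en-1-yl)butyl]-3-(prop-1-en-2-yl)cyclopentan-1-one
Product: 18 (2S,3S)-2-[(1S,2R,3S)-1-{[tert-butyl(dimethyl)silyl]oxy}-4,4-dimethoxy-3-methyl-2-(prop-2-en-1-yl)butyl]-3-(prop-1-en-2-yl)cyclopentan-1-one
Conditions: TBSOTf, 2,6-lutidine, CH2Cl2, −78 °C
Reagents that add atoms: tert-butyldimethylsilyl trifluoromethanesulfonate, CC(C)(C)[Si](C)(C)OS(=O)(=O)C(F)(F)F
Why: Silyl triflate silylation protects the hindered C6 hydroxyl at low temperature, where retro-aldol cleavage and acetal activation do not compete.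

Step 9
Reactants: 18 (2S,3S)-2-[(1S,2R,3S)-1-{[tert-butyl(dimethyl)silyl]oxy}-4,4-dimethoxy-3-methyl-2-(prop-2-en-1-yl)butyl]-3-(prop-1-en-2-yl)cyclopentan-1-one
Product: 20 (4S,5S)-5-[(1S,2R,3S)-1-{[tert-butyl(dimethyl)silyl]oxy}-4,4-dimethoxy-3-methyl-2-(prop-2-en-1-yl)butyl]-4-(prop-1-en-2-yl)cyclopent-1-en-1-yl trifluoromethanesulfonate, via potassium enolate 19 (not isolated)
Conditions: KN(SiMe3)2, THF, −78 °C; then PhNTf2, −78 → 0 °C
Reagents that add atoms: N-phenylbis(trifluoromethanesulfonimide), O=S(=O)(N(c1ccccc1)S(=O)(=O)C(F)(F)F)C(F)(F)F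
Why: Kinetic deprotonation at the unhindered C3 methylene and O-sulfonylation of the enolate (enol triflate formation) give the C3=C4 vinyl triflate, a masked methyl-substituted alkene that is inert to electrophilic oxidants.

Step 10
Reactants: 20 (4S,5S)-5-[(1S,2R,3S)-1-{[tert-butyl(dimethyl)silyl]oxy}-4,4-dimethoxy-3-methyl-2-(prop-2-en-1-yl)butyl]-4-(prop-1-en-2-yl)cyclopent-1-en-1-yl trifluoromethanesulfonate
Product: 21 (4S,5S)-5-[(1S,2R,3S)-1-{[tert-butyl(dimethyl)silyl]oxy}-3-methyl-4-oxo-2-(prop-2-en-1-yl)butyl]-4-(prop-1-en-2-yl)cyclopent-1-en-1-yl trifluoromethanesulfonate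
Conditions: PPTS (cat.), acetone/H2O (10:1), 50 °C
Reagents that add atoms: water, O
Why: Mild acid-catalysed acetal hydrolysis frees the C12 aldehyde while the silyl ether and the vinyl triflate survive.

Step 11
Reactants: 21 (4S,5S)-5-[(1S,2R,3S)-1-{[tert-butyl(dimethyl)silyl]oxy}-3-methyl-4-oxo-2-(prop-2-en-1-yl)butyl]-4-(prop-1-en-2-yl)cyclopent-1-en-1-yl trifluoromethanesulfonate
Product: 23 (4S,5S)-5-[(1S,2R,3S,4S)-4-(acetyloxy)-1-{[tert-butyl(dimethyl)silyl]oxy}-3,7-dimethyl-2-(prop-2-en-1-yl)oct-6-en-1-yl]-4-(prop-1-en-2-yl)cyclopent-1-en-1-yl trifluoromethanesulfonate, via barium alkoxide 22 (not isolated)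
Conditions: BaI2, lithium biphenylide (LiC12H10), THF, 23 °C (activated barium); 1-chloro-3-methylbut-2-ene, −78 °C; then 21, −78 °C; then Ac2O, −78 → 0 °C
Reagents that add atoms: 1-chloro-3-methylbut-2-ene (prenyl chloride), CC(C)=CCCl; acetic anhydride, CC(=O)OC(C)=O
Why: α-Selective addition of the prenylbarium reagent (Yamamoto allylbarium chemistry) under Felkin–Anh control sets C12 (methyl and oxygen syn, minor epimer removed by chromatography), and the barium alkoxide is acetylated in the same flask.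

Step 12
Reactants: 23 (4S,5S)-5-[(1S,2R,3S,4S)-4-(acetyloxy)-1-{[tert-butyl(dimethyl)silyl]oxy}-3,7-dimethyl-2-(prop-2-en-1-yl)oct-6-en-1-yl]-4-(prop-1-en-2-yl)cyclopent-1-en-1-yl trifluoromethanesulfonate
Product: 24 (4S,5S)-5-[(1S,2R,3S,4S)-4-(acetyloxy)-1-{[tert-butyl(dimethyl)silyl]oxy}-5-[(2R)-3,3-dimethyloxiran-2-yl]-3-methyl-2-(prop-2-en-1-yl)pentyl]-4-(prop-1-en-2-yl)cyclopent-1-en-1-yl trifluoromethanesulfonate
Conditions: Shi ketone from D-fructose (1,2:4,5-di-O-isopropylidene-β-D-erythro-hexo-2,3-diulo-2,6-pyranose, 30 mol %), KHSO5 (as 2KHSO5·KHSO4·K2SO4), K2CO3, Bu4NHSO4, MeCN/(MeO)2CH2/aq. Na2B4O7 buffer, 0 °C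
Reagents that add atoms: potassium peroxymonosulfate, [K+].[O-]S(=O)(=O)OO
Why: Shi asymmetric epoxidation, in which the chiral dioxirane attacks only the trisubstituted prenyl alkene through a spiro transition state and forms the C14–O bond with R configuration by reagent control.

Step 13
Reactants: 24 (4S,5S)-5-[(1S,2R,3S,4S)-4-(acetyloxy)-1-{[tert-butyl(dimethyl)silyl]oxy}-5-[(2R)-3,3-dimethyloxiran-2-yl]-3-methyl-2-(prop-2-en-1-yl)pentyl]-4-(prop-1-en-2-yl)cyclopent-1-en-1-yl trifluoromethanesulfonate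
Product: 25 (3aS,4S,5R,8aS)-5-{(2S,3S)-3-(acetyloxy)-4-[(2R)-3,3-dimethyloxiran-2-yl]butan-2-yl}-4-{[tert-butyl(dimethyl)silyl]oxy}-8-methyl-1,3a,4,5,6,8a-hexahydroazulen-3-yl trifluoromethanesulfonate
Conditions: second-generation Grubbs catalyst RuCl2(=CHPh)(H2IMes)(PCy3) (10 mol %), toluene (2 mM), 80 °C
Reagents that add atoms: none
Why: Ring-closing metathesis of the allyl and isopropenyl groups closes the trans-fused seven-membered ring as its C9=C10 trisubstituted alkene, with no other metathesis-active alkene left in the molecule.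

Step 14
Reactants: 25 (3aS,4S,5R,8aS)-5-{(2S,3S)-3-(acetyloxy)-4-[(2R)-3,3-dimethyloxiran-2-yl]butan-2-yl}-4-{[tert-butyl(dimethyl)silyl]oxy}-8-methyl-1,3a,4,5,6,8a-hexahydroazulen-3-yl trifluoromethanesulfonate
Product: 26 (3aS,4S,5R,7S,8R,8aS)-5-{(2S,3S)-3-(acetyloxy)-4-[(2R)-3,3-dimethyloxiran-2-yl]butan-2-yl}-4-{[tert-butyl(dimethyl)silyl]oxy}-7,8-epoxy-8-methyl-1,3a,4,5,6,7,8,8a-octahydroazulen-3-yl trifluoromethanesulfonate
Conditions: mCPBA, NaHCO3, CH2Cl2, −20 → 0 °C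
Reagents that add atoms: 3-chloroperoxybenzoic acid, OOC(=O)c1cccc(Cl)c1
Why: Prilezhaev epoxidation of the only nucleophilic alkene from the face opposite the C6 silyloxy group and the C7 side chain (the face of H1) forms the C9–O bond with S configuration under substrate control.

Step 15
Reactants: 26 (3aS,4S,5R,7S,8R,8aS)-5-{(2S,3S)-3-(acetyloxy)-4-[(2R)-3,3-dimethyloxiran-2-yl]butan-2-yl}-4-{[tert-butyl(dimethyl)silyl]oxy}-7,8-epoxy-8-methyl-1,3a,4,5,6,7,8,8a-octahydroazulen-3-yl trifluoromethanesulfonate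
Product: 27 (3aS,4S,5R,7S,8aS)-5-[(2S,3S,5R)-3-(acetyloxy)-6-methyl-5-[(trimethylsilyl)oxy]hept-6-en-2-yl]-4-{[tert-butyl(dimethyl)silyl]oxy}-8-methylidene-7-[(trimethylsilyl)oxy]-1,3a,4,5,6,7,8,8a-octahydroazulen-3-yl trifluoromethanesulfonate
Conditions: Me3SiOTf, DBU, toluene, 0 → 23 °C
Reagents that add atoms: trimethylsilyl trifluoromethanesulfonate, C[Si](C)(C)OS(=O)(=O)C(F)(F)F
Why: Noyori epoxide-to-allyl silyl ether isomerisation opens both O-silylated epoxides at their tertiary carbons with proton loss from the adjacent methyl groups, so the C9–O and C14–O bonds are retained with their configuration and the two 1,1-disubstituted alkenes are created.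

Step 16
Reactants: 27 (3aS,4S,5R,7S,8aS)-5-[(2S,3S,5R)-3-(acetyloxy)-6-methyl-5-[(trimethylsilyl)oxy]hept-6-en-2-yl]-4-{[tert-butyl(dimethyl)silyl]oxy}-8-methylidene-7-[(trimethylsilyl)oxy]-1,3a,4,5,6,7,8,8a-octahydroazulen-3-yl trifluoromethanesulfonate
Product: 28 (2S,3S,5R)-2-[(3aR,4S,5R,7S,8aS)-4-{[tert-butyl(dimethyl)silyl]oxy}-3-methyl-8-methylidene-7-[(trimethylsilyl)oxy]-1,3a,4,5,6,7,8,8a-octahydroazulen-5-yl]-6-methyl-5-[(trimethylsilyl)oxy]hept-6-en-3-yl acetate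
Conditions: Me2Zn, Pd(PPh3)4 (5 mol %), THF, 23 → 50 °C
Reagents that add atoms: dimethylzinc, C[Zn]C
Why: Negishi cross-coupling of the vinyl triflate with dimethylzinc unmasks the C3=C4 methyl-substituted alkene and tolerates the acetate and silyl ethers.

Step 17
Reactants: 28 (2S,3S,5R)-2-[(3aR,4S,5R,7S,8aS)-4-{[tert-butyl(dimethyl)silyl]oxy}-3-methyl-8-methylidene-7-[(trimethylsilyl)oxy]-1,3a,4,5,6,7,8,8a-octahydroazulen-5-yl]-6-methyl-5-[(trimethylsilyl)oxy]hept-6-en-3-yl acetate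
Product: 29 (2S,3S,5R)-2-[(3aR,4S,5R,7S,8aS)-4,7-dihydroxy-3-methyl-8-methylidene-1,3a,4,5,6,7,8,8a-octahydroazulen-5-yl]-5-hydroxy-6-methylhept-6-en-3-yl acetate
Conditions: HF·pyridine, pyridine, THF, 0 → 23 °C
Reagents that add atoms: none
Why: Buffered fluoride desilylation removes the three silyl ethers without acetate cleavage or migration and gives the target.

## Compound list

1 | (E)-pent-3-en-2-ol (racemic) | C/C=C/C(C)O | starting material
2 | (2S,3E)-pent-3-en-2-ol | C/C=C/[C@H](C)O | intermediate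
3 | pent-4-enoyl chloride | C=CCCC(=O)Cl | starting material
4 | (2S,3E)-pent-3-en-2-yl pent-4-enoate | C/C=C/[C@H](C)OC(=O)CCC=C | intermediate
5 | trimethyl{[(1E)-1-{[(2S,3E)-pent-3-en-2-yl]oxy}penta-1,4-dien-1-yl]oxy}silane | C=CC/C=C(\O[C@@H](C)/C=C/C)O[Si](C)(C)C | intermediate
6 | trimethylsilyl (2R,3R,4E)-3-methyl-2-(prop-2-en-1-yl)hex-4-enoate | C/C=C/[C@@H](C)[C@@H](CC=C)C(=O)O[Si](C)(C)C | intermediate
7 | methyl (2R,3R,4E)-3-methyl-2-(prop-2-en-1-yl)hex-4-enoate | C/C=C/[C@@H](C)[C@@H](CC=C)C(=O)OC | intermediate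
8 | methyl (2R,3S)-3-methyl-4-oxo-2-(prop-2-en-1-yl)butanoate | O=C[C@@H](C)[C@@H](CC=C)C(=O)OC | intermediate
9 | methyl (2R,3S)-4,4-dimethoxy-3-methyl-2-(prop-2-en-1-yl)butanoate | COC(OC)[C@@H](C)[C@@H](CC=C)C(=O)OC | intermediate
10 | (2R,3S)-4,4-dimethoxy-3-methyl-2-(prop-2-en-1-yl)butanal | COC(OC)[C@@H](C)[C@@H](CC=C)C=O | intermediate
11 | (prop-1-en-2-yl)magnesium bromide | CC(=C)[Mg]Br | starting material
12 | 9-chloro-9-borabicyclo[3.3.1]nonane | ClB1C2CCCC1CCC2 | starting material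
13 | 9-(prop-1-en-2-yl)-9-borabicyclo[3.3.1]nonane | CC(=C)B1C2CCCC1CCC2 | intermediate
14 | cyclopent-2-en-1-one | O=C1C=CCC1 | starting material
15 | 9-{[(3S)-3-(prop-1-en-2-yl)cyclopent-1-en-1-yl]oxy}-9-borabicyclo[3.3.1]nonane | CC(=C)[C@H]1CCC(OB2C3CCCC2CCC3)=C1 | intermediate
16 | (2S,3S)-2-[(1S,2R,3S)-1-(9-borabicyclo[3.3.1]nonan-9-yloxy)-4,4-dimethoxy-3-methyl-2-(prop-2-en-1-yl)butyl]-3-(prop-1-en-2-yl)cyclopentan-1-one | COC(OC)[C@@H](C)[C@@H](CC=C)[C@H](OB3C4CCCC3CCC4)[C@H]2C(=O)CC[C@@H]2C(C)=C | intermediate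
17 | (2S,3S)-2-[(1S,2R,3S)-1-hydroxy-4,4-dimethoxy-3-methyl-2-(prop-2-en-1-yl)butyl]-3-(prop-1-en-2-yl)cyclopentan-1-one | COC(OC)[C@@H](C)[C@@H](CC=C)[C@H](O)[C@H]2C(=O)CC[C@@H]2C(C)=C | intermediate
18 | (2S,3S)-2-[(1S,2R,3S)-1-{[tert-butyl(dimethyl)silyl]oxy}-4,4-dimethoxy-3-methyl-2-(prop-2-en-1-yl)butyl]-3-(prop-1-en-2-yl)cyclopentan-1-one | COC(OC)[C@@H](C)[C@@H](CC=C)[C@H](O[Si](C)(C)C(C)(C)C)[C@H]2C(=O)CC[C@@H]2C(C)=C | intermediate
19 | potassium (4S,5S)-5-[(1S,2R,3S)-1-{[tert-butyl(dimethyl)silyl]oxy}-4,4-dimethoxy-3-methyl-2-(prop-2-en-1-yl)butyl]-4-(prop-1-en-2-yl)cyclopent-1-en-1-olate | COC(OC)[C@@H](C)[C@@H](CC=C)[C@H](O[Si](C)(C)C(C)(C)C)[C@H]2C([O-])=CC[C@@H]2C(C)=C.[K+] | intermediate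
20 | (4S,5S)-5-[(1S,2R,3S)-1-{[tert-butyl(dimethyl)silyl]oxy}-4,4-dimethoxy-3-methyl-2-(prop-2-en-1-yl)butyl]-4-(prop-1-en-2-yl)cyclopent-1-en-1-yl trifluoromethanesulfonate | COC(OC)[C@@H](C)[C@@H](CC=C)[C@H](O[Si](C)(C)C(C)(C)C)[C@H]2C(OS(=O)(=O)C(F)(F)F)=CC[C@@H]2C(C)=C | intermediate
21 | (4S,5S)-5-[(1S,2R,3S)-1-{[tert-butyl(dimethyl)silyl]oxy}-3-methyl-4-oxo-2-(prop-2-en-1-yl)butyl]-4-(prop-1-en-2-yl)cyclopent-1-en-1-yl trifluoromethanesulfonate | O=C[C@@H](C)[C@@H](CC=C)[C@H](O[Si](C)(C)C(C)(C)C)[C@H]2C(OS(=O)(=O)C(F)(F)F)=CC[C@@H]2C(C)=C | intermediate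
22 | chlorobarium alkoxide of the (12S)-alcohol, i.e. 23 with O–BaCl in place of OAc | CC(C)=CC[C@H](O[Ba]Cl)[C@@H](C)[C@@H](CC=C)[C@H](O[Si](C)(C)C(C)(C)C)[C@H]2C(OS(=O)(=O)C(F)(F)F)=CC[C@@H]2C(C)=C | intermediate
23 | (4S,5S)-5-[(1S,2R,3S,4S)-4-(acetyloxy)-1-{[tert-butyl(dimethyl)silyl]oxy}-3,7-dimethyl-2-(prop-2-en-1-yl)oct-6-en-1-yl]-4-(prop-1-en-2-yl)cyclopent-1-en-1-yl trifluoromethanesulfonate | CC(C)=CC[C@H](OC(C)=O)[C@@H](C)[C@@H](CC=C)[C@H](O[Si](C)(C)C(C)(C)C)[C@H]2C(OS(=O)(=O)C(F)(F)F)=CC[C@@H]2C(C)=C | intermediate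
24 | (4S,5S)-5-[(1S,2R,3S,4S)-4-(acetyloxy)-1-{[tert-butyl(dimethyl)silyl]oxy}-5-[(2R)-3,3-dimethyloxiran-2-yl]-3-methyl-2-(prop-2-en-1-yl)pentyl]-4-(prop-1-en-2-yl)cyclopent-1-en-1-yl trifluoromethanesulfonate | CC1(C)O[C@@H]1C[C@H](OC(C)=O)[C@@H](C)[C@@H](CC=C)[C@H](O[Si](C)(C)C(C)(C)C)[C@H]2C(OS(=O)(=O)C(F)(F)F)=CC[C@@H]2C(C)=C | intermediate
25 | (3aS,4S,5R,8aS)-5-{(2S,3S)-3-(acetyloxy)-4-[(2R)-3,3-dimethyloxiran-2-yl]butan-2-yl}-4-{[tert-butyl(dimethyl)silyl]oxy}-8-methyl-1,3a,4,5,6,8a-hexahydroazulen-3-yl trifluoromethanesulfonate | CC1(C)O[C@@H]1C[C@H](OC(C)=O)[C@@H](C)[C@H]3CC=C(C)[C@H]2CC=C(OS(=O)(=O)C(F)(F)F)[C@@H]2[C@H]3O[Si](C)(C)C(C)(C)C | intermediate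
26 | (3aS,4S,5R,7S,8R,8aS)-5-{(2S,3S)-3-(acetyloxy)-4-[(2R)-3,3-dimethyloxiran-2-yl]butan-2-yl}-4-{[tert-butyl(dimethyl)silyl]oxy}-7,8-epoxy-8-methyl-1,3a,4,5,6,7,8,8a-octahydroazulen-3-yl trifluoromethanesulfonate (epoxide oxygen on the face of H1) | CC1(C)O[C@@H]1C[C@H](OC(C)=O)[C@@H](C)[C@H]3C[C@@H]4O[C@]4(C)[C@H]2CC=C(OS(=O)(=O)C(F)(F)F)[C@@H]2[C@H]3O[Si](C)(C)C(C)(C)C | intermediate
27 | (3aS,4S,5R,7S,8aS)-5-[(2S,3S,5R)-3-(acetyloxy)-6-methyl-5-[(trimethylsilyl)oxy]hept-6-en-2-yl]-4-{[tert-butyl(dimethyl)silyl]oxy}-8-methylidene-7-[(trimethylsilyl)oxy]-1,3a,4,5,6,7,8,8a-octahydroazulen-3-yl trifluoromethanesulfonate | C=C(C)[C@H](O[Si](C)(C)C)C[C@H](OC(C)=O)[C@@H](C)[C@H]1C[C@H](O[Si](C)(C)C)C(=C)[C@H]2CC=C(OS(=O)(=O)C(F)(F)F)[C@@H]2[C@H]1O[Si](C)(C)C(C)(C)C | intermediate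
28 | (2S,3S,5R)-2-[(3aR,4S,5R,7S,8aS)-4-{[tert-butyl(dimethyl)silyl]oxy}-3-methyl-8-methylidene-7-[(trimethylsilyl)oxy]-1,3a,4,5,6,7,8,8a-octahydroazulen-5-yl]-6-methyl-5-[(trimethylsilyl)oxy]hept-6-en-3-yl acetate | C=C(C)[C@H](O[Si](C)(C)C)C[C@H](OC(C)=O)[C@@H](C)[C@H]1C[C@H](O[Si](C)(C)C)C(=C)[C@H]2CC=C(C)[C@@H]2[C@H]1O[Si](C)(C)C(C)(C)C | intermediate
29 | (2S,3S,5R)-2-[(3aR,4S,5R,7S,8aS)-4,7-dihydroxy-3-methyl-8-methylidene-1,3a,4,5,6,7,8,8a-octahydroazulen-5-yl]-5-hydroxy-6-methylhept-6-en-3-yl acetate (CNP0281601.4) | C=C(C)[C@H](O)C[C@H](OC(C)=O)[C@@H](C)[C@H]1C[C@H](O)C(=C)[C@H]2CC=C(C)[C@@H]2[C@H]1O | target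

## Step count and risks

Total step count: 17. Longest linear sequence: 16 (steps 1–5 and 7–17; step 6 is a one-step reagent branch).

The three steps most likely to fail are 7, 14 and 15.

**Step 7 (the new step).** The alkenyl-9-BBN may transmetalate or turn the rhodium enolate over poorly. The fallback uses known chemistry and sets out from 14. Copper-catalysed conjugate addition of 11 (CuBr·SMe2 5 mol %, THF, −78 °C) gives the racemic enolate bromomagnesium 3-(prop-1-en-2-yl)cyclopent-1-en-1-olate F1, which is trapped at −78 °C with enantiopure 10. The (S)-enolate reacts through the matched anti/Felkin chair to give 17. The (R)-enolate gives the mismatched diastereomer (2R,3R)-2-[(1R,2R,3S)-1-hydroxy-4,4-dimethoxy-3-methyl-2-(prop-2-en-1-yl)butyl]-3-(prop-1-en-2-yl)cyclopentan-1-one F2, which is removed by chromatography. Absolute control thus passes from the catalyst to the aldehyde, at the cost of at most half of the enolate being productive, and the route is rejoined at 17.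

**Step 14.** The peracid may not discriminate the two faces of the C9=C10 alkene well enough. The fallback sets out from 25 and replaces substrate control by reagent control: the enantiomer of the ketone used in step 12 (ent-Shi ketone, made from L-sorbose; KHSO5, K2CO3, pH 10.5, 0 °C). Its spiro transition-state model delivers oxygen to the face that gives 9S, matched with the substrate bias. It comes back to the route at 26 and makes no compound outside the list (F0).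

**Step 15.** Silyl triflate activation could divert to a hydride shift (ketone), to the endocyclic C1=C10 alkene, or to participation by the C12 acetate. The fallback sets out from 26 and opens the epoxides homolytically instead: Cp2TiCl (trivalent titanium, made from Cp2TiCl2 and manganese dust, THF, 23 °C) cleaves each epoxide at the tertiary C–O bond, and β-hydride elimination from the methyl group gives the diol (3aS,4S,5R,7S,8aS)-5-[(2S,3S,5R)-3-(acetyloxy)-5-hydroxy-6-methylhept-6-en-2-yl]-4-{[tert-butyl(dimethyl)silyl]oxy}-7-hydroxy-8-methylidene-1,3a,4,5,6,7,8,8a-octahydroazulen-3-yl trifluoromethanesulfonate F3. Silylation (Me3SiCl, imidazole, CH2Cl2) returns to the route at 27.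

Further compounds
F1 | step 7 | bromomagnesium 3-(prop-1-en-2-yl)cyclopent-1-en-1-olate (racemic) | CC(=C)C1CCC(O[Mg]Br)=C1
F2 | step 7 | (2R,3R)-2-[(1R,2R,3S)-1-hydroxy-4,4-dimethoxy-3-methyl-2-(prop-2-en-1-yl)butyl]-3-(prop-1-en-2-yl)cyclopentan-1-one | COC(OC)[C@@H](C)[C@@H](CC=C)[C@@H](O)[C@@H]2C(=O)CC[C@H]2C(C)=C
F0 | step 14 | none | none
F3 | step 15 | (3aS,4S,5R,7S,8aS)-5-[(2S,3S,5R)-3-(acetyloxy)-5-hydroxy-6-methylhept-6-en-2-yl]-4-{[tert-butyl(dimethyl)silyl]oxy}-7-hydroxy-8-methylidene-1,3a,4,5,6,7,8,8a-octahydroazulen-3-yl trifluoromethanesulfonate | C=C(C)[C@H](O)C[C@H](OC(C)=O)[C@@H](C)[C@H]1C[C@H](O)C(=C)[C@H]2CC=C(OS(=O)(=O)C(F)(F)F)[C@@H]2[C@H]1O[Si](C)(C)C(C)(C)C
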